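## Retrosynthetic overview
1. Target butenolide acid ⇒ exo-to-endo olefin migration from the α-methylene paraconic acid. Its C-3 stereocentre is sacrificial and C-2 carries the stereochemical information.
2. α-Methylene paraconic acid ⇒ cut the C3–C(carbinol) bond and the lactone C–O bond: enantioselective organocatalytic aldol–lactonisation of itaconic anhydride with 14-acetoxytetradecanal. This is a 1:1 adduct holding all 21 C and 6 O of the target, and it sets 2R.
3. 14-Acetoxytetradecanal ⇒ oxidation and mono-acetylation of tetradecane-1,14-diol.
4. Ring order: the only ring, the γ-lactone, forms in the key step as the anhydride ring opens to the free CO2H. No ring event follows.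

The squaramide, quinidine- or quinine-derived, is used as the pseudoenantiomer that directs attack onto the Si face of the aldehyde (giving 2R). The sense is checked in the first run.

## Route

Step 1
Reactants: 1 tetradecane-1,14-diol
Product: 2 14-hydroxytetradecyl acetate
Conditions: Ac2O (1.0 equiv), pyridine, THF, 0 °C to rt; chromatography, recovered 1 and diacetate recycled
Reagents that add atoms: acetic anhydride, CC(=O)OC(C)=O
Why: Statistical mono-O-acylation (nucleophilic acyl substitution) of a symmetric diol whose remote OH groups react independently gives about half the mass as 2, which separates easily by polarity from 1 and the diacetate; no stereocentre is involved.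

Step 2
Reactants: 2 14-hydroxytetradecyl acetate
Product: 3 14-oxotetradecyl acetate (14-acetoxytetradecanal)
Conditions: TEMPO (10 mol %), PhI(OAc)2 (1.1 equiv), CH2Cl2, rt; NaHCO3 wash, short silica plug (acid-free aldehyde)
Reagents that add atoms: none
Why: The TEMPO/oxoammonium (Piancatelli–Margarita) oxidation of a primary alcohol stops at the aldehyde under near-neutral conditions that leave the acetate untouched; no stereocentre is involved.

Step 3
Reactants: 3 14-oxotetradecyl acetate; 4 itaconic anhydride (3-methylideneoxolane-2,5-dione)
Product: 6 (2R,3S)-2-(13-acetoxytridecyl)-4-methylidene-5-oxooxolane-3-carboxylic acid, via aldol adduct 5 (not isolated)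
Conditions: N-[3,5-bis(trifluoromethyl)phenyl]squaramide of 9-amino-9-deoxyepiquinidine or 9-amino-9-deoxyepiquinine (10 mol %, pseudoenantiomer giving the 2R lactone), 4 (2.0 equiv, syringe pump over 12 h), 4 Å MS, MTBE/THF 9:1, −20 °C, 72 h; 1 M HCl and water washes; crystallisation
Reagents that add atoms: none
Why: Proposed new method: itaconic anhydride is used for the first time as the enolisable anhydride in a bifunctional amine–squaramide-catalysed formal cycloaddition with an unactivated linear aldehyde; the quinuclidine removes the doubly activated ring CH2 proton (the same deprotonation that drives the amine-catalysed itaconic-to-citraconic isomerisation), the squaramide-bound ion pair delivers the α-carbon of the dienolate (the site that also reacts in the known lithium itaconate dianion aldol) to the Si face of 3 to set 2R, and the alkoxide of 5 closes across the ring onto the distal carbonyl through a bicyclo[2.2.1] tetrahedral intermediate, which irreversibly opens the anhydride to the γ-lactone and the free acid; the closest known reaction type is the squaramide-catalysed aldol–lactonisation of homophthalic and arylsuccinic anhydrides with aldehydes (a catalytic asymmetric Fittig paraconic acid synthesis).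

Step 4
Reactants: 6 (2R,3S)-2-(13-acetoxytridecyl)-4-methylidene-5-oxooxolane-3-carboxylic acid
Product: 9 (2R)-2-(13-acetoxytridecyl)-4-methyl-5-oxo-2,5-dihydrofuran-3-carboxylic acid, via mixed anhydride 7 (not isolated), via isomerised mixed anhydride 8 (not isolated)
Conditions: Ac2O (5 equiv), NaOAc (10 mol %), toluene, 90 °C, 2 h; then THF/H2O, rt
Reagents that add atoms: none
Why: Activating the carboxyl as mixed anhydride 7 makes H-3 (α to the acyl group and allylic) acidic enough for acetate-mediated dienolisation, γ-protonation at the exocyclic CH2 (a 1,3-prototropic olefin migration, the classical acetic anhydride conversion of protolichesterinic into lichesterinic acid) gives the tetrasubstituted, doubly conjugated alkene 8, and water then attacks the acetyl carbonyl of 8 to release 9, so C-3 is erased (both C-3 epimers of 6 converge) while C-2 is untouched and stays R.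

## Compound list
1 | tetradecane-1,14-diol | OCCCCCCCCCCCCCCO | starting material
2 | 14-hydroxytetradecyl acetate | CC(=O)OCCCCCCCCCCCCCCO | intermediate
3 | 14-oxotetradecyl acetate (14-acetoxytetradecanal) | CC(=O)OCCCCCCCCCCCCCC=O | intermediate
4 | itaconic anhydride (3-methylideneoxolane-2,5-dione) | C=C1CC(=O)OC1=O | starting material
5 | (3S)-3-[(1R)-14-acetoxy-1-hydroxytetradecyl]-4-methylideneoxolane-2,5-dione (aldol adduct, not isolated) | CC(=O)OCCCCCCCCCCCCC[C@@H](O)[C@H]1C(=O)OC(=O)C1=C | intermediate
6 | (2R,3S)-2-(13-acetoxytridecyl)-4-methylidene-5-oxooxolane-3-carboxylic acid (trans) | CC(=O)OCCCCCCCCCCCCC[C@H]1OC(=O)C(=C)[C@@H]1C(=O)O | intermediate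
7 | acetic (2R,3S)-2-(13-acetoxytridecyl)-4-methylidene-5-oxooxolane-3-carboxylic anhydride (not isolated) | CC(=O)OCCCCCCCCCCCCC[C@H]1OC(=O)C(=C)[C@@H]1C(=O)OC(C)=O | intermediate
8 | acetic (2R)-2-(13-acetoxytridecyl)-4-methyl-5-oxo-2,5-dihydrofuran-3-carboxylic anhydride (not isolated) | CC(=O)OCCCCCCCCCCCCC[C@H]1OC(=O)C(C)=C1C(=O)OC(C)=O | intermediate
9 | (2R)-2-(13-acetoxytridecyl)-4-methyl-5-oxo-2,5-dihydrofuran-3-carboxylic acid | CC(=O)OCCCCCCCCCCCCC[C@H]1OC(=O)C(C)=C1C(=O)O | target

Total step count: 4. Longest linear sequence: 4 (1 → 2 → 3 → 6 → 9).

## Steps most likely to fail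

**Step 3 (the proposed new step).**
- The dienolate may be protonated at the exocyclic carbon (4 → citraconic anhydride) faster than it adds to an unactivated aldehyde.
- It may react at its γ-carbon instead of the α-carbon.
- Adduct 5 may tautomerise to the hydroxyalkyl maleic anhydride, which cannot lactonise for geometric reasons.
- The accumulating acid may slow the catalyst.
- The minor cis diastereomer may carry 2S. For this reason 6 is isolated, each diastereomer is checked by chiral HPLC, and the cis isomer is removed if needed.

The fallback uses known chemistry only, sets out from 3 and returns at 9. A β-isocupreidine (10 mol %)-catalysed asymmetric Morita–Baylis–Hillman reaction of 3 with 1,1,1,3,3,3-hexafluoropropan-2-yl acrylate (DMF, −55 °C) gives 1,1,1,3,3,3-hexafluoropropan-2-yl (3R)-16-acetoxy-3-hydroxy-2-methylidenehexadecanoate F1. Ozonolysis (O3, CH2Cl2, −78 °C; Me2S) gives 1,1,1,3,3,3-hexafluoropropan-2-yl (3R)-16-acetoxy-3-hydroxy-2-oxohexadecanoate F2. Neutral Wittig olefination with ethyl 2-(triphenylphosphoranylidene)propanoate (toluene, rt to 60 °C) gives 1-ethyl 4-(1,1,1,3,3,3-hexafluoropropan-2-yl) (2E)-3-[(1R)-14-acetoxy-1-hydroxytetradecyl]-2-methylbut-2-enedioate F3. Its hydroxyl closes on the cis ethyl ester in the same flask to give 1,1,1,3,3,3-hexafluoropropan-2-yl (2R)-2-(13-acetoxytridecyl)-4-methyl-5-oxo-2,5-dihydrofuran-3-carboxylate F4. The activated hexafluoroisopropyl ester is then hydrolysed selectively beside the acetate and the lactone (NaHCO3, THF/H2O, 0 °C; then pH 3) to give 9. The stereocentre is again set by an organocatalyst. This path replaces steps 3 and 4 with four operations.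

**Step 4.** The migration may stall, or C-2 may partly racemise through the 2-oxyfuran dienolate of 8 under hot acetate conditions. The fallback sets out from 6 and returns directly at 9. It replaces enolisation chemistry with a rhodium-hydride olefin migration (RhCl3·3H2O 5 mol %, i-PrOH, 80 °C). Hydrometalation of the exocyclic alkene followed by β-hydride elimination toward C-3 moves the double bond under neutral conditions. No carboxyl activation and no enolate are involved, so H-2 is never acidified. No new compound is made on this path (F0).

**Step 1.** The statistical acetylation caps the yield near 50 % and depends on recycling. The fallback sets out from 1 and returns at 2. The diol is desymmetrised by phase-controlled monobromination (48 % aq HBr, toluene, reflux), in which the bromo alcohol moves into the toluene away from the acid, giving 14-bromotetradecan-1-ol F5. SN2 displacement with KOAc (DMF, 80 °C) then gives 2.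

## Further compounds
F1 | step 3 | 1,1,1,3,3,3-hexafluoropropan-2-yl (3R)-16-acetoxy-3-hydroxy-2-methylidenehexadecanoate | CC(=O)OCCCCCCCCCCCCC[C@@H](O)C(=C)C(=O)OC(C(F)(F)F)C(F)(F)F
F2 | step 3 | 1,1,1,3,3,3-hexafluoropropan-2-yl (3R)-16-acetoxy-3-hydroxy-2-oxohexadecanoate | CC(=O)OCCCCCCCCCCCCC[C@@H](O)C(=O)C(=O)OC(C(F)(F)F)C(F)(F)F
F3 | step 3 | 1-ethyl 4-(1,1,1,3,3,3-hexafluoropropan-2-yl) (2E)-3-[(1R)-14-acetoxy-1-hydroxytetradecyl]-2-methylbut-2-enedioate | CCOC(=O)/C(C)=C(/C(=O)OC(C(F)(F)F)C(F)(F)F)[C@H](O)CCCCCCCCCCCCCOC(C)=O
F4 | step 3 | 1,1,1,3,3,3-hexafluoropropan-2-yl (2R)-2-(13-acetoxytridecyl)-4-methyl-5-oxo-2,5-dihydrofuran-3-carboxylate | CC(=O)OCCCCCCCCCCCCC[C@H]1OC(=O)C(C)=C1C(=O)OC(C(F)(F)F)C(F)(F)F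
F0 | step 4 | none | none
F5 | step 1 | 14-bromotetradecan-1-ol | OCCCCCCCCCCCCCCBr
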